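**Plan**
Numbering: C8 is the hydroxylated bridgehead and C8' the CH bridgehead. C7 (ArCH) and C9 (CH2) sit on C8, C7' and C9' on C8'. Ring A is C7'–O–C9–C8–C8' and ring B is C7–O–C9'–C8'–C8. Ar = 3,5-dimethoxy-4-(triisopropylsilyloxy)phenyl.
Cuts: the benzylic bonds C7'–O and C7–O are opened to a pentaol, C9 is returned to a lactone carbonyl, C9'–OH to C9'–Si and C8–OH to C8–H. C8–C7 and C8'–C9' are then cut in one operation.
Enabling feature: the ring A atoms C7'–O–C9–C8–C8' are a masked γ-aryl butyrolactone. C8' holds the C9' arm anti to the C7' aryl group and C8 holds the ArCH(O) carbon C7. This is the pattern left by an anti 1,4-addition to a γ-aryl butenolide followed by aldol capture of the enolate.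
Forward: the butenolide is made by ring-closing metathesis. A three-component coupling joins all six core carbons and both aryl groups. C8 is hydroxylated, C9'–Si is oxidised to C9'–OH, the lactone is reduced, and ring A and then ring B close in one acid step.
Stereochemistry: C7' comes from a Sharpless kinetic resolution, C8' is set anti to C7', and C8–OH is set anti to C9'. C7 is set, and C7' re-formed, exo on the cis-fused bicycle under control of C8 and C8'.

Key step: step 7

Assumption: the sense of the kinetic resolution follows the usual empirical model for secondary allylic alcohols with the aryl group as the carbinol substituent, so L-(+)-DIPT leaves the (S)-alcohol unreacted.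

**Step 1**
Reactants: 1 syringaldehyde
Product: 2 3,5-dimethoxy-4-(triisopropylsilyloxy)benzaldehyde
Conditions: TIPSCl, imidazole, DMAP (cat.), DMF, rt
Reagents that add atoms: chlorotriisopropylsilane, CC(C)[Si](Cl)(C(C)C)C(C)C
Why: Imidazole-promoted O-silylation of a phenol; flanked by two methoxy groups, the bulky silyl ether should survive Grignard reagents, amide bases, basic peroxide and LiAlH4 and still fall to fluoride at the end.

**Step 2**
Reactants: 2 3,5-dimethoxy-4-(triisopropylsilyloxy)benzaldehyde; 3 vinylmagnesium bromide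
Product: 4 rac-1-Ar-prop-2-en-1-ol
Conditions: THF, −78 → 0 °C; sat. aq NH4Cl
Reagents that add atoms: none
Why: Grignard 1,2-addition to a non-enolisable aromatic aldehyde should give the racemic allylic alcohol needed for the resolution.

**Step 3**
Reactants: 4 rac-1-Ar-prop-2-en-1-ol
Product: 5 (S)-1-Ar-prop-2-en-1-ol
Conditions: Ti(OiPr)4 (0.2 equiv), L-(+)-DIPT (0.24 equiv), t-BuOOH (0.6 equiv, decane), 4 Å MS, CH2Cl2, −20 °C
Reagents that add atoms: none
Why: Sharpless kinetic resolution; the (R)-alcohol is the matched partner of the L-(+)-tartrate catalyst and is epoxidised first, so just past half conversion the slow-reacting (S)-alcohol, which carries the future C7' configuration, should remain enantioenriched and separable from the polar epoxy alcohol.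

**Step 4**
Reactants: 5 (S)-1-Ar-prop-2-en-1-ol; 6 acryloyl chloride
Product: 7 (S)-1-Ar-prop-2-en-1-yl acrylate
Conditions: Et3N, DMAP (cat.), CH2Cl2, 0 °C
Reagents that add atoms: none
Why: O-acylation with an acid chloride does not touch the C–O bond of the stereocentre, so the configuration is retained.

**Step 5**
Reactants: 7 (S)-1-Ar-prop-2-en-1-yl acrylate
Product: 8 (S)-5-Ar-furan-2(5H)-one
Conditions: second-generation Grubbs catalyst RuCl2(=CHPh)(PCy3)(SIMes) (5 mol %), CH2Cl2 (0.01 M), reflux
Reagents that add atoms: none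
Why: Ring-closing metathesis of allyl acrylates to butenolides is routine with this catalyst, is driven by loss of ethene, and runs in a neutral medium that leaves the base-sensitive C7' stereocentre alone.

**Step 6**
Reactants: 9 (chloromethyl)isopropoxydimethylsilane
Product: 10 (isopropoxydimethylsilyl)methylmagnesium chloride
Conditions: Mg turnings, BrCH2CH2Br (drops), THF, reflux → rt
Reagents that add atoms: magnesium, [Mg]
Why: Direct magnesium insertion into the α-silyl C–Cl bond is the standard preparation of this hydroxymethyl anion equivalent, and the branched isopropoxy group shields silicon from attack by the reagent itself.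

**Step 7**
Reactants: 8 (S)-5-Ar-furan-2(5H)-one; 10 (isopropoxydimethylsilyl)methylmagnesium chloride; 2 3,5-dimethoxy-4-(triisopropylsilyloxy)benzaldehyde
Product: 12 (3R,4S,5S)-5-Ar-3-[Ar(hydroxy)methyl]-4-[(isopropoxydimethylsilyl)methyl]dihydrofuran-2(3H)-one (C7 carbinol epimers), via chloromagnesium enolate 11 (not isolated)
Conditions: CuBr·SMe2 (20 mol %), THF, −78 °C, 10 (1.15 equiv) added over 1 h; then 2 (1.3 equiv), −78 → −50 °C; sat. aq NH4Cl
Reagents that add atoms: none
Why: Transmetallation of 10 to monovalent copper gives a magnesium cuprate that binds the C8=C8' bond on the face away from the C7' aryl group; oxidative addition to a trivalent copper β-alkyl species and reductive elimination make C9'–C8', and the released enolate 11 attacks the carbonyl carbon of 2 through C8 to make C8–C7. The closest known reaction type is the copper-catalysed conjugate addition of Grignard reagents to γ-substituted butenolides with aldol trapping, and this silylmethyl Grignard reagent is an established partner in copper-catalysed 1,4-additions. No ring is closed; the lactone of 8 survives and later supplies C7', C8', C8 and C9 of ring A. C8' is controlled by C7' (anti addition, 4,5-trans) and C8 by the new C9' arm (aldehyde approach anti to it, 3,4-trans), while the C7 carbinol forms without control, which is harmless because C8 is planarised again in step 8 and C7 is ionised in step 11. The step needs 1,4- over 1,2-addition and C–C bond formation over removal of the acidic benzylic γ-hydrogen; the soft cuprate, the weakly basic α-silyl carbanion, slow addition of 10 at −78 °C so that it never accumulates, and late addition of 2 so that it meets only the enolate should secure this.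

**Step 8**
Reactants: 12 (3R,4S,5S)-5-Ar-3-[Ar(hydroxy)methyl]-4-[(isopropoxydimethylsilyl)methyl]dihydrofuran-2(3H)-one
Product: 14 (3R,4R,5S)-5-Ar-3-hydroxy-3-[Ar(hydroxy)methyl]-4-[(isopropoxydimethylsilyl)methyl]dihydrofuran-2(3H)-one (C7 carbinol epimers), via dilithium enolate alkoxide 13 (not isolated)
Conditions: LiN(iPr)2 (LDA, 2.5 equiv), THF, −78 → −40 °C; 2-(benzenesulfonyl)-3-phenyloxaziridine (1.5 equiv), −78 °C; sat. aq NH4Cl
Reagents that add atoms: 2-(benzenesulfonyl)-3-phenyloxaziridine, O=S(=O)(c1ccccc1)N1OC1c1ccccc1; lithium diisopropylamide, [Li]N(C(C)C)C(C)C (supplies the lithium of 13 only)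
Why: Fráter–Seebach-type dianion formation, in which the C7 alkoxide is too poor a leaving group for β-elimination and the doubly charged species resists retro-aldol cleavage, is followed by Davis oxaziridine hydroxylation of the planar C8 enolate on the face anti to the adjacent C9' arm, which sets C8 with OH trans and C7 cis to C9'.

**Step 9**
Reactants: 14 (3R,4R,5S)-5-Ar-3-hydroxy-3-[Ar(hydroxy)methyl]-4-[(isopropoxydimethylsilyl)methyl]dihydrofuran-2(3H)-one
Product: 15 (3R,4R,5S)-5-Ar-3-hydroxy-3-[Ar(hydroxy)methyl]-4-(hydroxymethyl)dihydrofuran-2(3H)-one (C7 carbinol epimers)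
Conditions: 30% aq H2O2, KHCO3, THF/MeOH (1:1), 40 °C
Reagents that add atoms: hydrogen peroxide, OO
Why: Tamao oxidation of the alkoxysilane (hydroperoxide adds to silicon and C9' migrates to oxygen) involves no stereocentre, its fluoride-free bicarbonate variant should spare the aryl silyl ethers, and an acyl shift of the lactone to the new primary hydroxyl would be harmless because either lactone reduces to 16.

**Step 10**
Reactants: 15 (3R,4R,5S)-5-Ar-3-hydroxy-3-[Ar(hydroxy)methyl]-4-(hydroxymethyl)dihydrofuran-2(3H)-one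
Product: 16 (2S,3R,4S)-1,4-bis-Ar-2,3-bis(hydroxymethyl)butane-1,2,4-triol (C1 = C7 epimers)
Conditions: LiAlH4 (excess), THF, 0 °C → rt; H2O, aq NaOH
Reagents that add atoms: none
Why: Hydride reduction of a lactone to the diol touches no stereocentre, and hindered aryl triisopropylsilyl ethers tolerate LiAlH4.

**Step 11**
Reactants: 16 (2S,3R,4S)-1,4-bis-Ar-2,3-bis(hydroxymethyl)butane-1,2,4-triol
Product: 18 (1S,2R,5R,6S)-2,6-bis-Ar-3,7-dioxabicyclo[3.3.0]octan-1-ol (bis-O-triisopropylsilyl 8-hydroxysyringaresinol; 7R,8S,7'S,8'R), via ring A tetrahydrofuran triol 17 (not isolated)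
Conditions: camphor-10-sulfonic acid (10 mol %), CH2Cl2 (0.01 M), 0 °C → rt, stopped at consumption of 17
Reagents that add atoms: none
Why: This is the acid-catalysed dehydrative cycloetherification used for furofuran lignans: C7', which has no β-hydroxyl to destabilise its cation, should ionise first and be captured by C9–OH (5-exo, ring A), then C7 ionises and is captured by C9'–OH (5-exo, ring B); the fixed C8/C8' pair allows only the cis-fused bicycle with OH and H on the convex face, and under kinetic control each aryl group should settle exo, which converges the C7 epimers to 7R and re-forms C7' as 7'S.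

**Step 12**
Reactants: 18 bis-O-triisopropylsilyl 8-hydroxysyringaresinol
Product: 19 8-hydroxysyringaresinol (7R,8S,7'S,8'R)
Conditions: Bu4NF (2.5 equiv), AcOH (2.5 equiv), THF, 0 °C
Reagents that add atoms: none
Why: Fluoride cleaves both aryl silyl ethers, and the acetic acid buffer keeps free phenoxide from opening the benzylic ethers through a quinone methide, so all four stereocentres stay untouched.

**Compound list**
1 | syringaldehyde | COc1cc(C=O)cc(OC)c1O | starting material
2 | 3,5-dimethoxy-4-(triisopropylsilyloxy)benzaldehyde | COc1cc(C=O)cc(OC)c1O[Si](C(C)C)(C(C)C)C(C)C | intermediate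
3 | vinylmagnesium bromide | C=C[Mg]Br | starting material
4 | rac-1-Ar-prop-2-en-1-ol | COc1cc(C(O)C=C)cc(OC)c1O[Si](C(C)C)(C(C)C)C(C)C | intermediate
5 | (S)-1-Ar-prop-2-en-1-ol | COc1cc([C@@H](O)C=C)cc(OC)c1O[Si](C(C)C)(C(C)C)C(C)C | intermediate
6 | acryloyl chloride | C=CC(=O)Cl | starting material
7 | (S)-1-Ar-prop-2-en-1-yl acrylate | COc1cc([C@@H](OC(=O)C=C)C=C)cc(OC)c1O[Si](C(C)C)(C(C)C)C(C)C | intermediate
8 | (S)-5-Ar-furan-2(5H)-one | COc1cc([C@H]2OC(=O)C=C2)cc(OC)c1O[Si](C(C)C)(C(C)C)C(C)C | intermediate
9 | (chloromethyl)isopropoxydimethylsilane | CC(C)O[Si](C)(C)CCl | starting material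
10 | (isopropoxydimethylsilyl)methylmagnesium chloride | CC(C)O[Si](C)(C)C[Mg]Cl | intermediate
11 | chloromagnesium enolate of (4S,5S)-5-Ar-4-[(isopropoxydimethylsilyl)methyl]dihydrofuran-2(3H)-one | COc1cc([C@H]2OC(O[Mg]Cl)=C[C@@H]2C[Si](C)(C)OC(C)C)cc(OC)c1O[Si](C(C)C)(C(C)C)C(C)C | intermediate
12 | (3R,4S,5S)-5-Ar-3-[Ar(hydroxy)methyl]-4-[(isopropoxydimethylsilyl)methyl]dihydrofuran-2(3H)-one, carbinol epimers | COc1cc([C@H]2OC(=O)[C@@H](C(O)c3cc(OC)c(O[Si](C(C)C)(C(C)C)C(C)C)c(OC)c3)[C@@H]2C[Si](C)(C)OC(C)C)cc(OC)c1O[Si](C(C)C)(C(C)C)C(C)C | intermediate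
13 | dilithium enolate alkoxide of 12 | COc1cc([C@H]2OC(O[Li])=C(C(O[Li])c3cc(OC)c(O[Si](C(C)C)(C(C)C)C(C)C)c(OC)c3)[C@@H]2C[Si](C)(C)OC(C)C)cc(OC)c1O[Si](C(C)C)(C(C)C)C(C)C | intermediate
14 | (3R,4R,5S)-5-Ar-3-hydroxy-3-[Ar(hydroxy)methyl]-4-[(isopropoxydimethylsilyl)methyl]dihydrofuran-2(3H)-one, carbinol epimers | COc1cc([C@H]2OC(=O)[C@](O)(C(O)c3cc(OC)c(O[Si](C(C)C)(C(C)C)C(C)C)c(OC)c3)[C@@H]2C[Si](C)(C)OC(C)C)cc(OC)c1O[Si](C(C)C)(C(C)C)C(C)C | intermediate
15 | (3R,4R,5S)-5-Ar-3-hydroxy-3-[Ar(hydroxy)methyl]-4-(hydroxymethyl)dihydrofuran-2(3H)-one, carbinol epimers | COc1cc([C@H]2OC(=O)[C@](O)(C(O)c3cc(OC)c(O[Si](C(C)C)(C(C)C)C(C)C)c(OC)c3)[C@@H]2CO)cc(OC)c1O[Si](C(C)C)(C(C)C)C(C)C | intermediate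
16 | (2S,3R,4S)-1,4-bis-Ar-2,3-bis(hydroxymethyl)butane-1,2,4-triol, C1 epimers | COc1cc([C@@H](O)[C@@H](CO)[C@](O)(CO)C(O)c2cc(OC)c(O[Si](C(C)C)(C(C)C)C(C)C)c(OC)c2)cc(OC)c1O[Si](C(C)C)(C(C)C)C(C)C | intermediate
17 | ring A tetrahydrofuran triol (C7'–O–C9 closed; C7-OH, C8-OH and C9'-OH free; 8S,7'S,8'R) | COc1cc([C@H]2OC[C@](O)(C(O)c3cc(OC)c(O[Si](C(C)C)(C(C)C)C(C)C)c(OC)c3)[C@@H]2CO)cc(OC)c1O[Si](C(C)C)(C(C)C)C(C)C | intermediate
18 | bis-O-triisopropylsilyl 8-hydroxysyringaresinol (7R,8S,7'S,8'R) | COc1cc([C@H]2OC[C@]3(O)[C@@H](c4cc(OC)c(O[Si](C(C)C)(C(C)C)C(C)C)c(OC)c4)OC[C@H]23)cc(OC)c1O[Si](C(C)C)(C(C)C)C(C)C | intermediate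
19 | 8-hydroxysyringaresinol (7R,8S,7'S,8'R) | COc1cc([C@H]2OC[C@]3(O)[C@@H](c4cc(OC)c(O)c(OC)c4)OC[C@H]23)cc(OC)c1O | target

**Step count**
Total: 12 steps. Longest linear sequence: 11 steps from syringaldehyde (steps 1–5 and 7–12). Step 6 is a one-step side branch.

**Steps most likely to fail**

Step 7. Proton transfer from the acidic benzylic γ-position of 8 to 10 or to enolate 11 would erode enantiopurity and stall the addition. Transfer of the silylmethyl group from copper may be slow, and the enolate may be quenched before it meets 2. The fallback makes the two bonds in separate operations, so that no basic enolate ever coexists with 8. Starting from 8, the copper-catalysed addition of 10 is run with Me3SiCl in the flask, and the enolate is silylated as it forms to the trimethylsilyl ketene acetal F1. Mild aqueous acid gives the trans-4,5-disubstituted lactone F2. LDA at −78 °C converts this into the lithium enolate F3, which adds to 2 anti to the C9' arm and rejoins the route at 12.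

Step 8. The second deprotonation at the hindered C8–H may be incomplete, and the monoanion may undergo retro-aldol cleavage. Alkoxide exchange at silicon and insufficient facial selectivity in the oxygen transfer are further risks. The fallback avoids strong base and brings in both oxygens by alkene oxidation. Starting from 12, MsCl/Et3N gives the C7 mesylate F4, and DBU eliminates it to the (E)-α-arylidene lactone F5. Catalytic OsO4 with N-methylmorpholine N-oxide then dihydroxylates C7=C8 from the face anti to the C9' arm, which rejoins the route at 14 as a single carbinol epimer.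

Step 11. A benzylic cation may be captured by the other benzylic hydroxyl instead of the primary one, or attacked in Friedel–Crafts fashion by the second electron-rich ring. Acid-induced epimerisation at C7 or C7' on prolonged exposure and loss of formaldehyde from C9 are also possible. The fallback never breaks the C7'–O bond and closes only ring B by ionisation. Starting from 15, catalytic camphor-10-sulfonic acid closes C9'–OH onto C7, which is cis to C9' on the lactone, to give the bicyclic hydroxy lactone F6. i-Bu2AlH at −78 °C gives the lactol F7. Et3SiH/BF3·OEt2 at −78 °C reduces the lactol carbon C9 to CH2, which rejoins the route at 18.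

**Further compounds**
F1 | step 7 | trimethylsilyl ketene acetal of (4S,5S)-5-Ar-4-[(isopropoxydimethylsilyl)methyl]dihydrofuran-2(3H)-one | COc1cc([C@H]2OC(O[Si](C)(C)C)=C[C@@H]2C[Si](C)(C)OC(C)C)cc(OC)c1O[Si](C(C)C)(C(C)C)C(C)C
F2 | step 7 | (4S,5S)-5-Ar-4-[(isopropoxydimethylsilyl)methyl]dihydrofuran-2(3H)-one | COc1cc([C@H]2OC(=O)C[C@@H]2C[Si](C)(C)OC(C)C)cc(OC)c1O[Si](C(C)C)(C(C)C)C(C)C
F3 | step 7 | lithium enolate of F2 | COc1cc([C@H]2OC(O[Li])=C[C@@H]2C[Si](C)(C)OC(C)C)cc(OC)c1O[Si](C(C)C)(C(C)C)C(C)C
F4 | step 8 | C7 methanesulfonate of 12 | COc1cc([C@H]2OC(=O)[C@@H](C(OS(C)(=O)=O)c3cc(OC)c(O[Si](C(C)C)(C(C)C)C(C)C)c(OC)c3)[C@@H]2C[Si](C)(C)OC(C)C)cc(OC)c1O[Si](C(C)C)(C(C)C)C(C)C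
F5 | step 8 | (4S,5S,E)-5-Ar-3-(Ar-methylidene)-4-[(isopropoxydimethylsilyl)methyl]dihydrofuran-2(3H)-one | COc1cc([C@H]2OC(=O)/C(=C/c3cc(OC)c(O[Si](C(C)C)(C(C)C)C(C)C)c(OC)c3)[C@@H]2C[Si](C)(C)OC(C)C)cc(OC)c1O[Si](C(C)C)(C(C)C)C(C)C
F6 | step 11 | 9-oxo analogue of 18 (bicyclic hydroxy lactone, configuration as in 18) | COc1cc([C@H]2OC(=O)[C@]3(O)[C@@H](c4cc(OC)c(O[Si](C(C)C)(C(C)C)C(C)C)c(OC)c4)OC[C@H]23)cc(OC)c1O[Si](C(C)C)(C(C)C)C(C)C
F7 | step 11 | 9-hydroxy analogue of 18 (lactol, C9 anomers) | COc1cc([C@H]2OC(O)[C@]3(O)[C@@H](c4cc(OC)c(O[Si](C(C)C)(C(C)C)C(C)C)c(OC)c4)OC[C@H]23)cc(OC)c1O[Si](C(C)C)(C(C)C)C(C)C
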